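**Retrosynthetic overview**
1. Target 24 comes from the 4-tetralone 19 by formylation at C3, O-alkylation, 1,2-reduction and acid-induced allylic transposition (the C4 carbonyl becomes the vinylic C4–H and C3 gains the CHO), followed by global desilylation.
2. The strategy rests on C1 carrying a 4-hydroxy-3,5-dimethoxyphenyl ring: C1 can therefore be the exocyclic methide carbon of a para-quinone methide, and the C1–C2 bond of ring B is cut there, C2 being the α-carbon of an aldehyde (the later CH2OH).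
3. Ring B is the only ring formed, by 6-exo closure of quinone methide keto aldehyde 15 to tetralone 17 with both stereocentres set; ring A and the pendant ring both come from syringaldehyde.
4. 15 comes from Ag2O oxidation of diarylmethane phenol 14, made by Negishi coupling (C8a–CH2 bond) of aryl bromide ketone 7 with benzylzinc 11; 7 comes from O-silylated 2-bromosyringaldehyde and the Grignard reagent of 2-(2-bromoethyl)-1,3-dioxolane.

Key step: step 12

Remark: locants C1–C8a are those of the dihydronaphthalene of the target (C1 aryl-bearing, C2 CH2OH-bearing, C3 CHO-bearing, C4 vinylic, ring A = C4a to C8a) and are kept for all bicyclic intermediates; the sense of induction in step 12 is assigned from the usual face-shielding model of diarylprolinol silyl ethers.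

**Route**

Step 1
Reactants: 1 syringaldehyde
Product: 2 3,5-dimethoxy-4-[(triisopropylsilyl)oxy]benzaldehyde
Conditions: TIPSCl, imidazole, DMF, rt
Reagents that add atoms: chlorotriisopropylsilane, CC(C)[Si](Cl)(C(C)C)C(C)C
Why: Imidazole-mediated silylation of the acidic phenol gives an aryl TIPS ether that tolerates the organometallic, acidic and oxidative steps up to the end of the route.

Step 2
Reactants: 2 3,5-dimethoxy-4-[(triisopropylsilyl)oxy]benzaldehyde
Product: 3 2-bromo-3,5-dimethoxy-4-[(triisopropylsilyl)oxy]benzaldehyde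
Conditions: NBS, DMF, rt
Reagents that add atoms: N-bromosuccinimide, O=C1CCC(=O)N1Br
Why: Electrophilic aromatic bromination takes place at one of the two equivalent free positions, each ortho and para to a methoxy group, as in the analogous bromination of 3,4,5-trimethoxybenzaldehyde.

Step 3
Reactants: 3 2-bromo-3,5-dimethoxy-4-[(triisopropylsilyl)oxy]benzaldehyde; 4 2-(2-bromoethyl)-1,3-dioxolane
Product: 6 1-{2-bromo-3,5-dimethoxy-4-[(triisopropylsilyl)oxy]phenyl}-3-(1,3-dioxolan-2-yl)propan-1-ol (racemic), via Grignard reagent 5 (not isolated)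
Conditions: Mg turnings, THF, 25–30 °C; then 3, THF, −78 → 0 °C; H2O work-up
Reagents that add atoms: none
Why: Grignard addition to the aldehyde, with the reagent formed below 30 °C and the aryl bromide and silyl ether inert at low temperature; the racemic carbinol centre is removed in step 4.

Step 4
Reactants: 6 1-{2-bromo-3,5-dimethoxy-4-[(triisopropylsilyl)oxy]phenyl}-3-(1,3-dioxolan-2-yl)propan-1-ol
Product: 7 1-{2-bromo-3,5-dimethoxy-4-[(triisopropylsilyl)oxy]phenyl}-3-(1,3-dioxolan-2-yl)propan-1-one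
Conditions: Dess–Martin periodinane, CH2Cl2, 0 °C → rt
Reagents that add atoms: none
Why: Dess–Martin oxidation of the benzylic secondary alcohol under near-neutral conditions leaves the dioxolane and the silyl ether intact.

Step 5
Reactants: 1 syringaldehyde
Product: 8 4-(benzyloxy)-3,5-dimethoxybenzaldehyde
Conditions: BnBr, K2CO3, DMF, rt
Reagents that add atoms: benzyl bromide, BrCc1ccccc1
Why: Williamson etherification of the phenoxide gives a benzyl ether that can later be removed by hydrogenolysis without touching the TIPS ether or the acetal.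

Step 6
Reactants: 8 4-(benzyloxy)-3,5-dimethoxybenzaldehyde
Product: 9 [4-(benzyloxy)-3,5-dimethoxyphenyl]methanol
Conditions: NaBH4, MeOH, 0 °C
Reagents that add atoms: none
Why: Borohydride reduction of an aromatic aldehyde to the benzylic alcohol.

Step 7
Reactants: 9 [4-(benzyloxy)-3,5-dimethoxyphenyl]methanol
Product: 10 2-(benzyloxy)-5-(chloromethyl)-1,3-dimethoxybenzene
Conditions: SOCl2, CH2Cl2, 0 °C
Reagents that add atoms: thionyl chloride, O=S(Cl)Cl
Why: Chlorodehydroxylation of an electron-rich benzylic alcohol through its chlorosulfite is fast at 0 °C and the benzyl aryl ether tolerates the HCl formed.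

Step 8
Reactants: 7 1-{2-bromo-3,5-dimethoxy-4-[(triisopropylsilyl)oxy]phenyl}-3-(1,3-dioxolan-2-yl)propan-1-one; 10 2-(benzyloxy)-5-(chloromethyl)-1,3-dimethoxybenzene
Product: 12 1-{2-[4-(benzyloxy)-3,5-dimethoxybenzyl]-3,5-dimethoxy-4-[(triisopropylsilyl)oxy]phenyl}-3-(1,3-dioxolan-2-yl)propan-1-one, via benzylzinc chloride 11 (not isolated)
Conditions: Zn dust, LiCl, THF, rt (10 → 11); then 7, Pd(OAc)2 (2 mol%), SPhos (4 mol%), THF, rt → 50 °C
Reagents that add atoms: none
Why: Negishi cross-coupling, in which LiCl-assisted zinc insertion gives the benzylzinc chloride and the Pd/SPhos system couples di-ortho-substituted aryl bromides; the coupling is placed after steps 3 and 4 because a benzylzinc reagent would add to the free aldehyde of 3 but leaves an aryl ketone untouched at these temperatures.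

Step 9
Reactants: 12 1-{2-[4-(benzyloxy)-3,5-dimethoxybenzyl]-3,5-dimethoxy-4-[(triisopropylsilyl)oxy]phenyl}-3-(1,3-dioxolan-2-yl)propan-1-one
Product: 13 3-(1,3-dioxolan-2-yl)-1-{2-(4-hydroxy-3,5-dimethoxybenzyl)-3,5-dimethoxy-4-[(triisopropylsilyl)oxy]phenyl}propan-1-one
Conditions: H2 (1 atm), Pd/C (10 wt% Pd), EtOAc, rt
Reagents that add atoms: none
Why: Hydrogenolysis of the benzyl aryl ether is much faster than reduction of the hindered, electron-rich aryl ketone, and the acetal and silyl ether are inert.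

Step 10
Reactants: 13 3-(1,3-dioxolan-2-yl)-1-{2-(4-hydroxy-3,5-dimethoxybenzyl)-3,5-dimethoxy-4-[(triisopropylsilyl)oxy]phenyl}propan-1-one
Product: 14 4-{2-(4-hydroxy-3,5-dimethoxybenzyl)-3,5-dimethoxy-4-[(triisopropylsilyl)oxy]phenyl}-4-oxobutanal
Conditions: 1 M HCl, THF, rt
Reagents that add atoms: water, O
Why: Acid-catalysed hydrolysis of the dioxolane frees the aliphatic aldehyde under conditions too mild to cleave the aryl TIPS ether or to dehydrate the 1,4-keto aldehyde, which is used without storage.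

Step 11
Reactants: 14 4-{2-(4-hydroxy-3,5-dimethoxybenzyl)-3,5-dimethoxy-4-[(triisopropylsilyl)oxy]phenyl}-4-oxobutanal
Product: 15 4-{2-[(3,5-dimethoxy-4-oxocyclohexa-2,5-dien-1-ylidene)methyl]-3,5-dimethoxy-4-[(triisopropylsilyl)oxy]phenyl}-4-oxobutanal (para-quinone methide)
Conditions: Ag2O, 4 Å MS, CH2Cl2, rt, dark; filtered through Celite, solution used at once
Reagents that add atoms: none
Why: Two-electron oxidation of a 4-benzyl-2,6-dimethoxyphenol by Ag2O gives the para-quinone methide; the methide carbon carries only an aryl group and H, so it cannot tautomerise to a vinylphenol, and the anhydrous, non-basic medium spares the aldehyde.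

Step 12
Reactants: 15 4-{2-[(3,5-dimethoxy-4-oxocyclohexa-2,5-dien-1-ylidene)methyl]-3,5-dimethoxy-4-[(triisopropylsilyl)oxy]phenyl}-4-oxobutanal
Product: 17 (1S,2S)-1-(4-hydroxy-3,5-dimethoxyphenyl)-6,8-dimethoxy-4-oxo-7-[(triisopropylsilyl)oxy]-1,2,3,4-tetrahydronaphthalene-2-carbaldehyde (1,2-trans), via catalyst enamine 16 (not isolated)
Conditions: (R)-2-{diphenyl[(trimethylsilyl)oxy]methyl}pyrrolidine (20 mol%), AcOH (20 mol%), CH2Cl2, −20 °C → rt
Reagents that add atoms: none
Why: The secondary amine condenses with the aliphatic aldehyde only and gives the (E)-enamine 16, whose nucleophilic carbon (C2, the α-carbon of the aldehyde) adds to the exocyclic methide carbon (C1) in a 1,6-addition driven by aromatisation of the dienone to the syringyl phenol; hydrolysis of the resulting iminium ion returns the catalyst. The closest known reaction type is the diarylprolinol silyl ether catalysed 1,6-addition of aldehydes to para-quinone methides, which is also known in ring-closing form in oxa-Michael/1,6-addition cascades leading to chromans. Ring B closes in a 6-exo-trig mode, since the C1=C bond of the methide is exocyclic to the new ring. C2 is controlled by the catalyst: the diphenyl(silyloxy)methyl group of the (R)-catalyst shields one face of the anti (E)-enamine, so that C1 is attacked by the Re face of the enamine carbon and 17 is formed as 2S, the mirror image of the sense delivered by the (S)-catalyst in intermolecular enamine additions. C1 is controlled relative to C2 by the cyclic transition state, in which the dienone ring and the pyrrolidine unit lie anti across the forming bond, which gives the 1,2-trans isomer (1S), expected also to be the more stable one. The step needs chemoselectivity for the enamine carbon over the ketone enol and the ketone oxygen, and 1,6- over 1,2- or 1,4-attack: the enamine is by far the strongest nucleophile present, only its attack at C1 gives a six-membered ring, and the dienone positions next to the carbonyl are blocked by methoxy groups.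

Step 13
Reactants: 17 (1S,2S)-1-(4-hydroxy-3,5-dimethoxyphenyl)-6,8-dimethoxy-4-oxo-7-[(triisopropylsilyl)oxy]-1,2,3,4-tetrahydronaphthalene-2-carbaldehyde
Product: 18 (1S,2S)-1-(4-hydroxy-3,5-dimethoxyphenyl)-2-(hydroxymethyl)-6,8-dimethoxy-7-[(triisopropylsilyl)oxy]-1,2,3,4-tetrahydronaphthalen-4-one
Conditions: NaBH4, EtOH/CH2Cl2, −78 °C
Reagents that add atoms: none
Why: Chemoselective borohydride reduction, because at −78 °C the aliphatic aldehyde is reduced far faster than the electron-rich aryl ketone; prompt reduction also removes the only epimerisable centre (C2) and the possibility of reversing step 12.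

Step 14
Reactants: 18 (1S,2S)-1-(4-hydroxy-3,5-dimethoxyphenyl)-2-(hydroxymethyl)-6,8-dimethoxy-7-[(triisopropylsilyl)oxy]-1,2,3,4-tetrahydronaphthalen-4-one
Product: 19 (1S,2S)-1-{3,5-dimethoxy-4-[(triisopropylsilyl)oxy]phenyl}-6,8-dimethoxy-7-[(triisopropylsilyl)oxy]-2-{[(triisopropylsilyl)oxy]methyl}-1,2,3,4-tetrahydronaphthalen-4-one
Conditions: TIPSCl (2.5 equiv), imidazole, DMAP (cat.), DMF, 40 °C
Reagents that add atoms: chlorotriisopropylsilane, CC(C)[Si](Cl)(C(C)C)C(C)C
Why: Silylation of the primary alcohol and of the newly freed phenol in one operation, so that neither is acylated in step 15 or alkylated in step 16 and all three oxygens can be released together at the end.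

Step 15
Reactants: 19 (1S,2S)-1-{3,5-dimethoxy-4-[(triisopropylsilyl)oxy]phenyl}-6,8-dimethoxy-7-[(triisopropylsilyl)oxy]-2-{[(triisopropylsilyl)oxy]methyl}-1,2,3,4-tetrahydronaphthalen-4-one
Product: 20 (1S,2R,3Z)-1-{3,5-dimethoxy-4-[(triisopropylsilyl)oxy]phenyl}-3-(hydroxymethylidene)-6,8-dimethoxy-7-[(triisopropylsilyl)oxy]-2-{[(triisopropylsilyl)oxy]methyl}-1,2,3,4-tetrahydronaphthalen-4-one
Conditions: NaH, HCO2Et, THF, 0 °C → rt; then 1 M HCl
Reagents that add atoms: ethyl formate, CCOC=O
Why: Crossed Claisen formylation at C3, the only enolisable position of the ketone, is driven by formation of the stabilised sodium enolate of the product; C1–H and C2–H are not acidic enough to epimerise (the change of descriptor at C2 is a priority change only).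

Step 16
Reactants: 20 (1S,2R,3Z)-1-{3,5-dimethoxy-4-[(triisopropylsilyl)oxy]phenyl}-3-(hydroxymethylidene)-6,8-dimethoxy-7-[(triisopropylsilyl)oxy]-2-{[(triisopropylsilyl)oxy]methyl}-1,2,3,4-tetrahydronaphthalen-4-one
Product: 21 (1S,2R,3E)-1-{3,5-dimethoxy-4-[(triisopropylsilyl)oxy]phenyl}-3-(isopropoxymethylidene)-6,8-dimethoxy-7-[(triisopropylsilyl)oxy]-2-{[(triisopropylsilyl)oxy]methyl}-1,2,3,4-tetrahydronaphthalen-4-one
Conditions: i-PrI, K2CO3, acetone, reflux
Reagents that add atoms: 2-iodopropane, CC(C)I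
Why: Alkylation of the hydroxymethylene ketone with a secondary iodide is the classical way to obtain the O-alkyl enol ether, whereas methyl iodide would largely C-alkylate the hindered C3; the E geometry is the expected one and is of no consequence.

Step 17
Reactants: 21 (1S,2R,3E)-1-{3,5-dimethoxy-4-[(triisopropylsilyl)oxy]phenyl}-3-(isopropoxymethylidene)-6,8-dimethoxy-7-[(triisopropylsilyl)oxy]-2-{[(triisopropylsilyl)oxy]methyl}-1,2,3,4-tetrahydronaphthalen-4-one
Product: 23 (1S,2R)-1-{3,5-dimethoxy-4-[(triisopropylsilyl)oxy]phenyl}-6,8-dimethoxy-7-[(triisopropylsilyl)oxy]-2-{[(triisopropylsilyl)oxy]methyl}-1,2-dihydronaphthalene-3-carbaldehyde, via allylic alcohol 22 (not isolated)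
Conditions: NaBH4, CeCl3·7H2O, MeOH/THF, 0 °C; then 1 M HCl, THF, 0 °C → rt
Reagents that add atoms: water, O
Why: Luche 1,2-reduction of the β-alkoxy enone gives allylic alcohol 22, which in acid ionises at the benzylic C4 with assistance of the enol ether oxygen, takes up water at the former methylidene carbon and loses isopropanol to give the enal conjugated with ring A (alkoxymethylene-ketone to unsaturated-aldehyde transposition); C1 and C2 take no part.

Step 18
Reactants: 23 (1S,2R)-1-{3,5-dimethoxy-4-[(triisopropylsilyl)oxy]phenyl}-6,8-dimethoxy-7-[(triisopropylsilyl)oxy]-2-{[(triisopropylsilyl)oxy]methyl}-1,2-dihydronaphthalene-3-carbaldehyde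
Product: 24 (1S,2R)-7-hydroxy-1-(4-hydroxy-3,5-dimethoxyphenyl)-2-(hydroxymethyl)-6,8-dimethoxy-1,2-dihydronaphthalene-3-carbaldehyde
Conditions: TBAF, AcOH, THF, 0 °C → rt, under argon
Reagents that add atoms: none
Why: Fluoride cleaves the two aryl and the primary alkyl Si–O bonds in one operation, and the acetic acid buffer keeps the phenoxides and the enal away from strongly basic conditions.

**Compound list**
1 | syringaldehyde (4-hydroxy-3,5-dimethoxybenzaldehyde) | COc1cc(C=O)cc(OC)c1O | starting material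
2 | 3,5-dimethoxy-4-[(triisopropylsilyl)oxy]benzaldehyde | COc1cc(C=O)cc(OC)c1O[Si](C(C)C)(C(C)C)C(C)C | intermediate
3 | 2-bromo-3,5-dimethoxy-4-[(triisopropylsilyl)oxy]benzaldehyde | COc1cc(C=O)c(Br)c(OC)c1O[Si](C(C)C)(C(C)C)C(C)C | intermediate
4 | 2-(2-bromoethyl)-1,3-dioxolane | BrCCC1OCCO1 | starting material
5 | [2-(1,3-dioxolan-2-yl)ethyl]magnesium bromide | Br[Mg]CCC1OCCO1 | intermediate
6 | 1-{2-bromo-3,5-dimethoxy-4-[(triisopropylsilyl)oxy]phenyl}-3-(1,3-dioxolan-2-yl)propan-1-ol (racemic) | COc1cc(C(O)CCC2OCCO2)c(Br)c(OC)c1O[Si](C(C)C)(C(C)C)C(C)C | intermediate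
7 | 1-{2-bromo-3,5-dimethoxy-4-[(triisopropylsilyl)oxy]phenyl}-3-(1,3-dioxolan-2-yl)propan-1-one | COc1cc(C(=O)CCC2OCCO2)c(Br)c(OC)c1O[Si](C(C)C)(C(C)C)C(C)C | intermediate
8 | 4-(benzyloxy)-3,5-dimethoxybenzaldehyde | COc1cc(C=O)cc(OC)c1OCc1ccccc1 | intermediate
9 | [4-(benzyloxy)-3,5-dimethoxyphenyl]methanol | COc1cc(CO)cc(OC)c1OCc1ccccc1 | intermediate
10 | 2-(benzyloxy)-5-(chloromethyl)-1,3-dimethoxybenzene | COc1cc(CCl)cc(OC)c1OCc1ccccc1 | intermediate
11 | [4-(benzyloxy)-3,5-dimethoxybenzyl]zinc chloride | COc1cc(C[Zn]Cl)cc(OC)c1OCc1ccccc1 | intermediate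
12 | 1-{2-[4-(benzyloxy)-3,5-dimethoxybenzyl]-3,5-dimethoxy-4-[(triisopropylsilyl)oxy]phenyl}-3-(1,3-dioxolan-2-yl)propan-1-one | COc1cc(Cc2c(OC)c(O[Si](C(C)C)(C(C)C)C(C)C)c(OC)cc2C(=O)CCC2OCCO2)cc(OC)c1OCc1ccccc1 | intermediate
13 | 3-(1,3-dioxolan-2-yl)-1-{2-(4-hydroxy-3,5-dimethoxybenzyl)-3,5-dimethoxy-4-[(triisopropylsilyl)oxy]phenyl}propan-1-one | COc1cc(Cc2c(OC)c(O[Si](C(C)C)(C(C)C)C(C)C)c(OC)cc2C(=O)CCC2OCCO2)cc(OC)c1O | intermediate
14 | 4-{2-(4-hydroxy-3,5-dimethoxybenzyl)-3,5-dimethoxy-4-[(triisopropylsilyl)oxy]phenyl}-4-oxobutanal | COc1cc(Cc2c(OC)c(O[Si](C(C)C)(C(C)C)C(C)C)c(OC)cc2C(=O)CCC=O)cc(OC)c1O | intermediate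
15 | 4-{2-[(3,5-dimethoxy-4-oxocyclohexa-2,5-dien-1-ylidene)methyl]-3,5-dimethoxy-4-[(triisopropylsilyl)oxy]phenyl}-4-oxobutanal (para-quinone methide; key-step precursor) | COC1=CC(=Cc2c(OC)c(O[Si](C(C)C)(C(C)C)C(C)C)c(OC)cc2C(=O)CCC=O)C=C(OC)C1=O | intermediate
16 | (E)-enamine of the aldehyde of 15 with (R)-2-{diphenyl[(trimethylsilyl)oxy]methyl}pyrrolidine | COC1=CC(=Cc2c(OC)c(O[Si](C(C)C)(C(C)C)C(C)C)c(OC)cc2C(=O)C/C=C/N2CCC[C@@H]2C(c2ccccc2)(c2ccccc2)O[Si](C)(C)C)C=C(OC)C1=O | intermediate
17 | (1S,2S)-1-(4-hydroxy-3,5-dimethoxyphenyl)-6,8-dimethoxy-4-oxo-7-[(triisopropylsilyl)oxy]-1,2,3,4-tetrahydronaphthalene-2-carbaldehyde (1,2-trans; key-step product) | COc1cc([C@H]2c3c(cc(OC)c(O[Si](C(C)C)(C(C)C)C(C)C)c3OC)C(=O)C[C@@H]2C=O)cc(OC)c1O | intermediate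
18 | (1S,2S)-1-(4-hydroxy-3,5-dimethoxyphenyl)-2-(hydroxymethyl)-6,8-dimethoxy-7-[(triisopropylsilyl)oxy]-1,2,3,4-tetrahydronaphthalen-4-one | COc1cc([C@H]2c3c(cc(OC)c(O[Si](C(C)C)(C(C)C)C(C)C)c3OC)C(=O)C[C@@H]2CO)cc(OC)c1O | intermediate
19 | (1S,2S)-1-{3,5-dimethoxy-4-[(triisopropylsilyl)oxy]phenyl}-6,8-dimethoxy-7-[(triisopropylsilyl)oxy]-2-{[(triisopropylsilyl)oxy]methyl}-1,2,3,4-tetrahydronaphthalen-4-one | COc1cc([C@H]2c3c(cc(OC)c(O[Si](C(C)C)(C(C)C)C(C)C)c3OC)C(=O)C[C@@H]2CO[Si](C(C)C)(C(C)C)C(C)C)cc(OC)c1O[Si](C(C)C)(C(C)C)C(C)C | intermediate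
20 | (1S,2R,3Z)-3-(hydroxymethylidene) derivative of 19 (chelated enol form of the 3-formyl ketone) | COc1cc([C@H]2c3c(cc(OC)c(O[Si](C(C)C)(C(C)C)C(C)C)c3OC)C(=O)/C(=C\O)[C@@H]2CO[Si](C(C)C)(C(C)C)C(C)C)cc(OC)c1O[Si](C(C)C)(C(C)C)C(C)C | intermediate
21 | (1S,2R,3E)-3-(isopropoxymethylidene) derivative of 19 | COc1cc([C@H]2c3c(cc(OC)c(O[Si](C(C)C)(C(C)C)C(C)C)c3OC)C(=O)/C(=C/OC(C)C)[C@@H]2CO[Si](C(C)C)(C(C)C)C(C)C)cc(OC)c1O[Si](C(C)C)(C(C)C)C(C)C | intermediate
22 | (1S,2R,3E)-4-hydroxy-3-(isopropoxymethylidene)tetralin from 21 (mixture of C4 epimers) | COc1cc([C@H]2c3c(cc(OC)c(O[Si](C(C)C)(C(C)C)C(C)C)c3OC)C(O)/C(=C/OC(C)C)[C@@H]2CO[Si](C(C)C)(C(C)C)C(C)C)cc(OC)c1O[Si](C(C)C)(C(C)C)C(C)C | intermediate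
23 | (1S,2R)-1-{3,5-dimethoxy-4-[(triisopropylsilyl)oxy]phenyl}-6,8-dimethoxy-7-[(triisopropylsilyl)oxy]-2-{[(triisopropylsilyl)oxy]methyl}-1,2-dihydronaphthalene-3-carbaldehyde | COc1cc([C@H]2c3c(cc(OC)c(O[Si](C(C)C)(C(C)C)C(C)C)c3OC)C=C(C=O)[C@@H]2CO[Si](C(C)C)(C(C)C)C(C)C)cc(OC)c1O[Si](C(C)C)(C(C)C)C(C)C | intermediate
24 | (1S,2R)-7-hydroxy-1-(4-hydroxy-3,5-dimethoxyphenyl)-2-(hydroxymethyl)-6,8-dimethoxy-1,2-dihydronaphthalene-3-carbaldehyde (CNP0313592.1) | COc1cc([C@H]2c3c(cc(OC)c(O)c3OC)C=C(C=O)[C@@H]2CO)cc(OC)c1O | target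

**Step count**
Total: 18 steps. Longest linear sequence: 15 steps (steps 1–4 and 8–18, from syringaldehyde).

**Steps most likely to fail**

Step 12. The ring closure may proceed with poor discrimination of the enamine face or of the cis/trans mode, and the addition may reverse through the enamine of 17, which would erode the selectivity. The ketone enol or ketone oxygen may also attack the methide carbon, or the amine may add to the methide and stall the cycle. The fallback gives up catalyst control and sets out from 15. Closure with achiral pyrrolidine at 20 mol% and AcOH in CH2Cl2 under equilibrating conditions should give the racemic trans tetralone aldehyde F1. Reduction with NaBH4 at −78 °C as in step 13 then gives the racemic trans hydroxymethyl tetralone F2. Its enantiomers are separated by preparative chromatography on an amylose tris-3,5-dimethylphenylcarbamate chiral stationary phase, and the 1S,2S enantiomer is 18, where the route is rejoined.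

Step 11. The unhindered quinone methide may oligomerise or be over-oxidised on the silver surface, and the free aldehyde may be oxidised or may condense while the methide is being formed. The fallback sets out from 13, which carries no aldehyde. Oxidation with PbO2 in CH2Cl2 gives the quinone methide acetal F3, which is trapped in the same flask by sodium p-toluenesulfinate and AcOH as the stable benzhydryl sulfone acetal F4. Hydrolysis with 1 M HCl in THF then frees the aldehyde to give the sulfone keto aldehyde F5. In a CH2Cl2/aqueous NaHCO3 two-phase mixture containing the catalyst of step 12, 1,6-elimination of sulfinate from the phenoxide releases 15 slowly in the flask, so that it never accumulates and closes directly to 17, where the route is rejoined.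

Step 8. Oxidative addition and transmetalation at the bromide flanked by an acyl and a methoxy group may be slow, so that the benzylzinc reagent is consumed by homocoupling or protonation. The fallback sets out from 10 and 3 and couples at the less hindered aldehyde stage with a boron nucleophile that tolerates the formyl group. Miyaura borylation of 10 with B2pin2, Pd2dba3, tri-p-anisylphosphine and KOAc in toluene at 50 °C gives the benzyl pinacol boronate F6. Suzuki–Miyaura coupling of this boronate with 3, using palladium diacetate, SPhos and K3PO4 in toluene/H2O at 80 °C, gives the 2-benzylbenzaldehyde F7. Addition of Grignard reagent 5 as in step 3 gives the secondary alcohol F8, and Dess–Martin oxidation as in step 4 returns to 12.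

**Further compounds**
F1 | step 12 | racemic trans-1-(4-hydroxy-3,5-dimethoxyphenyl)-6,8-dimethoxy-4-oxo-7-[(triisopropylsilyl)oxy]-1,2,3,4-tetrahydronaphthalene-2-carbaldehyde | COc1cc([C@H]2c3c(cc(OC)c(O[Si](C(C)C)(C(C)C)C(C)C)c3OC)C(=O)C[C@@H]2C=O)cc(OC)c1O.COc1cc([C@@H]2c3c(cc(OC)c(O[Si](C(C)C)(C(C)C)C(C)C)c3OC)C(=O)C[C@H]2C=O)cc(OC)c1O
F2 | step 12 | racemic trans-1-(4-hydroxy-3,5-dimethoxyphenyl)-2-(hydroxymethyl)-6,8-dimethoxy-7-[(triisopropylsilyl)oxy]-1,2,3,4-tetrahydronaphthalen-4-one | COc1cc([C@H]2c3c(cc(OC)c(O[Si](C(C)C)(C(C)C)C(C)C)c3OC)C(=O)C[C@@H]2CO)cc(OC)c1O.COc1cc([C@@H]2c3c(cc(OC)c(O[Si](C(C)C)(C(C)C)C(C)C)c3OC)C(=O)C[C@H]2CO)cc(OC)c1O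
F3 | step 11 | 1-{2-[(3,5-dimethoxy-4-oxocyclohexa-2,5-dien-1-ylidene)methyl]-3,5-dimethoxy-4-[(triisopropylsilyl)oxy]phenyl}-3-(1,3-dioxolan-2-yl)propan-1-one | COC1=CC(=Cc2c(OC)c(O[Si](C(C)C)(C(C)C)C(C)C)c(OC)cc2C(=O)CCC2OCCO2)C=C(OC)C1=O
F4 | step 11 | 3-(1,3-dioxolan-2-yl)-1-{2-[(4-hydroxy-3,5-dimethoxyphenyl)(4-methylbenzenesulfonyl)methyl]-3,5-dimethoxy-4-[(triisopropylsilyl)oxy]phenyl}propan-1-one (racemic) | COc1cc(C(c2c(OC)c(O[Si](C(C)C)(C(C)C)C(C)C)c(OC)cc2C(=O)CCC2OCCO2)S(=O)(=O)c2ccc(C)cc2)cc(OC)c1O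
F5 | step 11 | 4-{2-[(4-hydroxy-3,5-dimethoxyphenyl)(4-methylbenzenesulfonyl)methyl]-3,5-dimethoxy-4-[(triisopropylsilyl)oxy]phenyl}-4-oxobutanal (racemic) | COc1cc(C(c2c(OC)c(O[Si](C(C)C)(C(C)C)C(C)C)c(OC)cc2C(=O)CCC=O)S(=O)(=O)c2ccc(C)cc2)cc(OC)c1O
F6 | step 8 | 2-[4-(benzyloxy)-3,5-dimethoxybenzyl]-4,4,5,5-tetramethyl-1,3,2-dioxaborolane | COc1cc(CB2OC(C)(C)C(C)(C)O2)cc(OC)c1OCc1ccccc1
F7 | step 8 | 2-[4-(benzyloxy)-3,5-dimethoxybenzyl]-3,5-dimethoxy-4-[(triisopropylsilyl)oxy]benzaldehyde | COc1cc(Cc2c(OC)c(O[Si](C(C)C)(C(C)C)C(C)C)c(OC)cc2C=O)cc(OC)c1OCc1ccccc1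
F8 | step 8 | 1-{2-[4-(benzyloxy)-3,5-dimethoxybenzyl]-3,5-dimethoxy-4-[(triisopropylsilyl)oxy]phenyl}-3-(1,3-dioxolan-2-yl)propan-1-ol (racemic) | COc1cc(Cc2c(OC)c(O[Si](C(C)C)(C(C)C)C(C)C)c(OC)cc2C(O)CCC2OCCO2)cc(OC)c1OCc1ccccc1
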